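Per day, in percent of the charge or in a logarithm: that is the quarrel between Ruth and Sam over this flask, which has [free monomer] at 0.20 M and 1 mol% initiator.

| setting | midnight | dawn | spring | flask |
|---|---|---|---|---|
| free monomer | 0.20 M | 0.20 M | 0.30 M | 0.20 M |
| initiator | 1.4 mol% | 2.2 mol% | 1 mol% | 1 mol% |
| remark | run made earlier | run made earlier | run made earlier |  |
| time |  |  |  | 15 d |

| run | time / d | monomer in chains / % | free monomer / % |
|---|---|---|---|
| midnight | 4.00 | 42 | 56 |
| midnight | 5.00 | 55 | 45 |
| midnight | 6.00 | 67 | 30 |
| midnight | 8.00 | 87 | 14 |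
| midnight | 10.0 | 96 | 5 |
| dawn | 4.00 | 61 | 43 |
| dawn | 5.00 | 76 | 28 |
| dawn | 6.00 | 82 | 17 |
| dawn | 8.00 | 97 | 4 |
| dawn | 10.0 | 98 | 3 |
| spring | 4.00 | 48 | 54 |
| spring | 5.00 | 59 | 38 |
| spring | 6.00 | 76 | 25 |
| spring | 8.00 | 92 | 10 |
| spring | 10.0 | 98 | 3 |

(scatter of a reading: 1.5 percentage points)

- the best time, 15 d at the latest, for monomer in chains
- the amount of monomer in chains, in percent of the free monomer charged, at that time

Sam holds that free monomer falls on a straight line. The midnight run, at the same [free monomer], lost 0.130 d⁻¹ of its charge between 4.00 d and 6.00 d, and that line meets zero at 8.31 d. Scaled by initiator, his line has the flask lose 0.0929 d⁻¹ and reach zero at 11.6 d, earlier than the limit.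

Ruth answers that the midnight run still read 14 % free monomer at 8.00 d. She calls the fall pseudo-first-order, with ln[free monomer] straight. From 4.00 d to 10.0 d, midnight gives 0.403 d⁻¹, and this line traces back to the full charge at 2.56 d.

Scaled to the flask's charged [initiator], that gives 0.288 d⁻¹. This is the working slope: the daily fall of ln[free monomer], taken as proportional to charged [initiator]. I side with Ruth. Holding that lag, I reckon 2.79 % free monomer left at 15 d, so the best time is the limit.

The forecast gave 15 d and 97 %: "No run shows chains falling, so the best time should be the limit".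

The flask gives 15.0 d and 98.2 %.

    living end + free monomer ⇌ idle complex, settled at all times (K = 6.40 M⁻¹)
    free monomer + initiator → living end + monomer in chains (k = 0.0420 M⁻¹ h⁻¹)
    free monomer + living end → monomer in chains + living end, rate k3*[living end]*[free monomer] (k = 13.0 M⁻¹ h⁻¹)

Free monomer still stood at 1.78 % in the flask at 15.0 d. Sam's figure has its region: from 1.50 d to 7.50 d the flask lost on average 0.106 d⁻¹ of its charge, against his 0.0929 d⁻¹. The working slope reckoned a logarithmic fall of 3.58 by 15 d; the flask shows 4.03.

In the neighbour flask with 0.080 M free monomer at the same loading, the working slope becomes 0.115 d⁻¹; holding the same lag, I reckon 23.9 % free monomer left at 15 d. The computed neighbour holds 34 % free monomer and 65.9 % in chains at that time, less in chains than this flask.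

(The readings were computed for substances that don't exist, noise included.)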